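**Retrosynthetic overview**
1. Feature: ring B hides a hydroquinone. Its oxygens on B C-1 and B C-4 stand para, and B C-1 sits between the oxygen on B C-2 and the ether oxygen on B C-6 that leads to C C-1. A 3-aryloxy-4-hydroxy-4-(1-methoxyvinyl)cyclobut-2-enone gives this 1,2,4,6-tetraoxygenated pattern on ring expansion.
2. Late disconnections: the eleven O-methyl groups (BBr3), the ring A–O–B C-1 ether (copper-catalysed arylation of the B C-1 phenol), and the methyl group on the B C-4 oxygen.
3. Key disconnection: the B C-3–B C-4 bond, leading back to the cyclobutenone. That comes from 1-methoxyvinyllithium and an aryl semisquarate, in which the crowded B C-6–O–C C-1 link is made as a vinylogous ester from semisquaric chloride.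
4. CDE phenol: E is joined to D, then D to C. Each cycle forms an aryl ether on a halobenzaldehyde and then converts CHO into OH by Baeyer–Villiger oxidation.
5. Ring order: rings E, D, C and A are bought as arenes. Ring B is the only ring built, on the oxygen of ring C, before ring A is attached.

Key step: step 12

Remark on labels: rings run A to E from the 3,5-dihydroxyphenoxy end. In rings B to E, C-1 is the carbon whose ether oxygen lies between two oxygenated carbons. "CDE-aryloxy" means 4-[2,4-dimethoxy-6-(2,4,6-trimethoxyphenoxy)phenoxy]-2,6-dimethoxyphenoxy.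
Assumption: the target is achiral. The two sp3 carbinol centres that occur on the way are racemic and are erased in the same or the next step.

**Step 1**
Reactants: 1 2,4,6-trimethoxybenzaldehyde
Product: 3 2,4,6-trimethoxyphenol, via 2,4,6-trimethoxyphenyl formate 2 (not isolated)
Conditions: mCPBA, CH2Cl2, 0 °C to rt; aq. NaHCO3 wash; then K2CO3 (cat.), MeOH, rt, Ar
Reagents that add atoms: mCPBA, O=C(OO)c1cccc(Cl)c1
Why: Baeyer–Villiger (Dakin-type) oxidation, in which the electron-rich aryl group migrates in the Criegee adduct and the formate shields the oxidisable phenol from peracid until mild methanolysis releases it.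

**Step 2**
Reactants: 4 1-fluoro-3,5-dimethoxybenzene
Product: 6 2-fluoro-4,6-dimethoxybenzaldehyde, via aryl iminium salt 5 (not isolated)
Conditions: POCl3, DMF, 0 to 90 °C; then H2O
Reagents that add atoms: DMF, CN(C)C=O; water, O
Why: Vilsmeier–Haack formylation should go para to one methoxy group and ortho to the other and to the small fluorine, as it does for the bromo and chloro analogues, and not to the crowded carbon between the two methoxy groups.

**Step 3**
Reactants: 3 2,4,6-trimethoxyphenol; 6 2-fluoro-4,6-dimethoxybenzaldehyde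
Product: 7 DE aldehyde 2,4-dimethoxy-6-(2,4,6-trimethoxyphenoxy)benzaldehyde
Conditions: Cs2CO3, DMSO, 100 °C, Ar
Reagents that add atoms: none
Why: SNAr at the fluorine ortho to the formyl group, where both methoxy groups are meta to the reacting carbon and so do not destabilise the Meisenheimer adduct, and attack on a C–F carbon tolerates the di-ortho-substituted phenoxide.

**Step 4**
Reactants: 7 DE aldehyde
Product: 9 DE phenol 2,4-dimethoxy-6-(2,4,6-trimethoxyphenoxy)phenol, via DE aryl formate 8 (not isolated)
Conditions: mCPBA, CH2Cl2, 0 °C to rt; aq. NaHCO3 wash; then K2CO3 (cat.), MeOH, rt, Ar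
Reagents that add atoms: mCPBA, O=C(OO)c1cccc(Cl)c1
Why: Baeyer–Villiger oxidation as in step 1, with ring D (two alkoxy groups and one aryloxy group ortho or para to CHO) as the migrating group, followed by formate methanolysis.

**Step 5**
Reactants: 9 DE phenol; 10 4-bromo-2,6-dimethoxybenzaldehyde
Product: 11 CDE aldehyde 4-[2,4-dimethoxy-6-(2,4,6-trimethoxyphenoxy)phenoxy]-2,6-dimethoxybenzaldehyde
Conditions: CuI (10 mol %), picolinic acid (20 mol %), K3PO4, DMSO, 90 °C, Ar
Reagents that add atoms: none
Why: Ullmann-type diaryl ether synthesis with a catalyst system suited to ortho-substituted phenols, helped by a bromide that is activated by the para formyl group and has only hydrogens next to it.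

**Step 6**
Reactants: 11 CDE aldehyde
Product: 13 CDE phenol 4-[2,4-dimethoxy-6-(2,4,6-trimethoxyphenoxy)phenoxy]-2,6-dimethoxyphenol, via CDE aryl formate 12 (not isolated)
Conditions: mCPBA, CH2Cl2, 0 °C to rt; aq. NaHCO3 wash; then K2CO3 (cat.), MeOH, rt, Ar
Reagents that add atoms: mCPBA, O=C(OO)c1cccc(Cl)c1
Why: Baeyer–Villiger oxidation of a 2,6-dimethoxy-4-aryloxybenzaldehyde by aryl migration, then methanolysis, which places the free hydroxyl on C C-1.

**Step 7**
Reactants: 14 diisopropyl squarate
Product: 16 3-isopropoxycyclobut-3-ene-1,2-dione, via 4-hydroxy-2,3-diisopropoxycyclobut-2-enone 15 (not isolated)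
Conditions: LiAlH(OtBu)3, THF, −78 to −20 °C; then 2 M HCl, CH2Cl2, rt
Reagents that add atoms: water, O
Why: The bulky hydride adds once, 1,2, to a squarate carbonyl, and acid then ionises the racemic carbinol and hydrolyses the alkoxy-stabilised allyl cation with loss of isopropanol, which is the standard squarate-to-3-alkoxycyclobutenedione transposition.

**Step 8**
Reactants: 16 3-isopropoxycyclobut-3-ene-1,2-dione
Product: 17 semisquaric acid (3-hydroxycyclobut-3-ene-1,2-dione)
Conditions: 2 M aq. HCl, THF, 50 °C; evaporation
Reagents that add atoms: water, O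
Why: Acid hydrolysis of a vinylogous ester by addition–elimination gives the strongly acidic vinylogous acid, which is left behind when the volatile components are evaporated.

**Step 9**
Reactants: 17 semisquaric acid
Product: 18 semisquaric chloride (3-chlorocyclobut-3-ene-1,2-dione)
Conditions: (COCl)2, DMF (cat.), CH2Cl2, rt to 40 °C
Reagents that add atoms: oxalyl chloride, O=C(Cl)C(=O)Cl
Why: A vinylogous carboxylic acid is converted into its vinylogous acid chloride through the catalytic chloroiminium species, as is done for squaric acid itself.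

**Step 10**
Reactants: 13 CDE phenol; 18 semisquaric chloride
Product: 20 CDE aryl semisquarate 3-(CDE-aryloxy)cyclobut-3-ene-1,2-dione, via sodium CDE phenoxide 19 (not isolated)
Conditions: NaH, THF, 0 °C; then added to 18 (1.2 equiv), THF, −78 to −20 °C; filtration, concentration
Reagents that add atoms: none
Why: Addition–elimination of a phenoxide on a vinylogous acid chloride is irreversible, whereas exchange on ester 16 would be uphill because aryloxide leaves better than isopropoxide, and attack at either olefinic carbon of the symmetric dione leads to the same product.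

**Step 11**
Reactants: 20 CDE aryl semisquarate; 21 methyl vinyl ether
Product: 23 racemic 4-hydroxy-4-(1-methoxyvinyl)-3-(CDE-aryloxy)cyclobut-2-en-1-one, via 1-methoxyvinyllithium 22 (not isolated)
Conditions: 21 (excess), t-BuLi, THF, −78 to 0 °C; then 20, THF, −78 °C; aq. NH4Cl at −78 °C; Et3N-deactivated silica
Reagents that add atoms: none
Why: 1,2-Addition of an organolithium to a cyclobutenedione goes to the carbonyl next to the aryloxy-bearing carbon, which is a plain ketone while the other carbonyl is deactivated as the vinylogous ester terminus; the new carbinol centre forms racemic and is erased in step 12.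

**Step 12**
Reactants: 23 racemic 4-hydroxy-4-(1-methoxyvinyl)-3-(CDE-aryloxy)cyclobut-2-en-1-one
Product: 26 BCDE hydroquinone 2-methoxy-6-(CDE-aryloxy)benzene-1,4-diol, via (Z)-dienylketene 24 (not isolated), via cyclohexadienone 25 (not isolated)
Conditions: degassed toluene (0.02 M), 110 °C, Ar, base-washed glassware
Reagents that add atoms: none
Why: This is a Moore-type rearrangement of a 4-alkenyl-4-hydroxycyclobutenone, a well-established thermal route to hydroquinones. Heating cleaves the bond between the carbonyl carbon and the carbinol carbon in a conrotatory 4π electrocyclic opening, and because the donor hydroxyl prefers to rotate outward, the 1-methoxyvinyl group rotates inward and lies on the same side as the ketene in 24. Ring B then closes by a thermal disrotatory 6π electrocyclisation that bonds the ketene carbonyl carbon (future B C-4) to the vinyl CH2 (future B C-3), and dienone 25 enolises irreversibly to the aromatic 26. In atom terms B C-1 derives from the carbinol carbon, B C-2 from the methoxy-bearing vinyl carbon, B C-5 from the ring CH and B C-6 from the carbon that carries the CDE-aryloxy group, so the pattern follows from the connectivity of 23 and no regiochemical choice arises. No stereocentre is created and the racemic carbinol centre vanishes. The step needs the ketene to close only onto the vinyl group, which is secured because both ortho carbons of ring C carry methoxy groups and cannot accept it, while dilution and exclusion of air and acid protect the ketene, the enol ether and the hydroquinone.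

**Step 13**
Reactants: 26 BCDE hydroquinone
Product: 27 BCDE phenol 2,4-dimethoxy-6-(CDE-aryloxy)phenol
Conditions: MeI (1.05 equiv), K2CO3 (1.1 equiv), degassed acetone, rt, Ar
Reagents that add atoms: iodomethane, CI
Why: Williamson etherification with one equivalent of MeI should take the B C-4 hydroxyl, which has only hydrogens beside it and is the more acidic one, whereas the B C-1 hydroxyl is buried between the methoxy and CDE-aryloxy groups and hydrogen-bonded to them, the same bias seen in mono-O-methylation of 2-tert-butylhydroquinone.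

**Step 14**
Reactants: 27 BCDE phenol; 28 1-bromo-3,5-dimethoxybenzene
Product: 29 undeca-O-methyl pentamer 1-(3,5-dimethoxyphenoxy)-2,4-dimethoxy-6-(CDE-aryloxy)benzene
Conditions: CuI (20 mol %), picolinic acid (40 mol %), K3PO4, DMSO, 100 °C, Ar
Reagents that add atoms: none
Why: Ullmann-type O-arylation with the CuI/picolinic acid system, which accepts 2,6-disubstituted phenols, using a bromide that is unhindered and carries only meta methoxy groups.

**Step 15**
Reactants: 29 undeca-O-methyl pentamer
Product: 30 target CNP0018313.0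
Conditions: BBr3 (excess, about 20 equiv), CH2Cl2, −78 °C to rt; then H2O, 0 °C, Ar; Sephadex LH-20
Reagents that add atoms: none
Why: Lewis-acid aryl methyl ether cleavage, in which BBr3 binds each methoxy oxygen and bromide attacks the methyl carbon by SN2, while the four diaryl ether links offer no sp3 carbon and stay intact.

**Compound list**
1 | 2,4,6-trimethoxybenzaldehyde | COc1cc(OC)c(C=O)c(OC)c1 | starting material
2 | 2,4,6-trimethoxyphenyl formate | COc1cc(OC)c(OC=O)c(OC)c1 | intermediate
3 | 2,4,6-trimethoxyphenol (ring E) | COc1cc(OC)c(O)c(OC)c1 | intermediate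
4 | 1-fluoro-3,5-dimethoxybenzene | COc1cc(F)cc(OC)c1 | starting material
5 | (2-fluoro-4,6-dimethoxybenzylidene)dimethyliminium dichlorophosphate | COc1cc(F)c(C=[N+](C)C)c(OC)c1.[O-]P(=O)(Cl)Cl | intermediate
6 | 2-fluoro-4,6-dimethoxybenzaldehyde (ring D) | COc1cc(F)c(C=O)c(OC)c1 | intermediate
7 | DE aldehyde, 2,4-dimethoxy-6-(2,4,6-trimethoxyphenoxy)benzaldehyde | COc1cc(OC)c(C=O)c(Oc2c(OC)cc(OC)cc2OC)c1 | intermediate
8 | DE aryl formate | COc1cc(OC)c(OC=O)c(Oc2c(OC)cc(OC)cc2OC)c1 | intermediate
9 | DE phenol, 2,4-dimethoxy-6-(2,4,6-trimethoxyphenoxy)phenol | COc1cc(OC)c(O)c(Oc2c(OC)cc(OC)cc2OC)c1 | intermediate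
10 | 4-bromo-2,6-dimethoxybenzaldehyde (ring C) | COc1cc(Br)cc(OC)c1C=O | starting material
11 | CDE aldehyde | O=Cc1c(OC)cc(Oc2c(OC)cc(OC)cc2Oc2c(OC)cc(OC)cc2OC)cc1OC | intermediate
12 | CDE aryl formate | O=COc1c(OC)cc(Oc2c(OC)cc(OC)cc2Oc2c(OC)cc(OC)cc2OC)cc1OC | intermediate
13 | CDE phenol | Oc1c(OC)cc(Oc2c(OC)cc(OC)cc2Oc2c(OC)cc(OC)cc2OC)cc1OC | intermediate
14 | diisopropyl squarate | CC(C)OC1=C(OC(C)C)C(=O)C1=O | starting material
15 | 4-hydroxy-2,3-diisopropoxycyclobut-2-en-1-one (racemic) | CC(C)OC1=C(OC(C)C)C(O)C1=O | intermediate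
16 | 3-isopropoxycyclobut-3-ene-1,2-dione | CC(C)OC1=CC(=O)C1=O | intermediate
17 | semisquaric acid | OC1=CC(=O)C1=O | intermediate
18 | semisquaric chloride | ClC1=CC(=O)C1=O | intermediate
19 | sodium CDE phenoxide | [Na+].[O-]c1c(OC)cc(Oc2c(OC)cc(OC)cc2Oc2c(OC)cc(OC)cc2OC)cc1OC | intermediate
20 | CDE aryl semisquarate, 3-(CDE-aryloxy)cyclobut-3-ene-1,2-dione | O=C1C=C(Oc2c(OC)cc(Oc3c(OC)cc(OC)cc3Oc3c(OC)cc(OC)cc3OC)cc2OC)C1=O | intermediate
21 | methyl vinyl ether | C=COC | starting material
22 | 1-methoxyvinyllithium | [Li]C(=C)OC | intermediate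
23 | 4-hydroxy-4-(1-methoxyvinyl)-3-(CDE-aryloxy)cyclobut-2-en-1-one (racemic) | C=C(OC)C1(O)C(Oc2c(OC)cc(Oc3c(OC)cc(OC)cc3Oc3c(OC)cc(OC)cc3OC)cc2OC)=CC1=O | intermediate
24 | (Z)-dienylketene, ketenyl and methoxyvinyl groups cis on the central double bond | O=C=C/C(Oc1c(OC)cc(Oc2c(OC)cc(OC)cc2Oc2c(OC)cc(OC)cc2OC)cc1OC)=C(O)\C(=C)OC | intermediate
25 | 4-hydroxy-5-methoxy-3-(CDE-aryloxy)cyclohexa-2,4-dien-1-one | O=C1C=C(Oc2c(OC)cc(Oc3c(OC)cc(OC)cc3Oc3c(OC)cc(OC)cc3OC)cc2OC)C(O)=C(OC)C1 | intermediate
26 | BCDE hydroquinone, free hydroxyls on B C-1 and B C-4 | Oc1cc(OC)c(O)c(Oc2c(OC)cc(Oc3c(OC)cc(OC)cc3Oc3c(OC)cc(OC)cc3OC)cc2OC)c1 | intermediate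
27 | BCDE phenol, free hydroxyl on B C-1 only | COc1cc(OC)c(O)c(Oc2c(OC)cc(Oc3c(OC)cc(OC)cc3Oc3c(OC)cc(OC)cc3OC)cc2OC)c1 | intermediate
28 | 1-bromo-3,5-dimethoxybenzene (ring A) | COc1cc(Br)cc(OC)c1 | starting material
29 | undeca-O-methyl pentamer | COc1cc(OC)cc(Oc2c(OC)cc(OC)cc2Oc2c(OC)cc(Oc3c(OC)cc(OC)cc3Oc3c(OC)cc(OC)cc3OC)cc2OC)c1 | intermediate
30 | CNP0018313.0, pentamer with all eleven hydroxyls free (achiral) | Oc1cc(O)cc(Oc2c(O)cc(O)cc2Oc2c(O)cc(Oc3c(O)cc(O)cc3Oc3c(O)cc(O)cc3O)cc2O)c1 | target

**Step count**
- Total steps: 15.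
- Longest linear sequence: 11 steps (step 1 or step 2, then steps 3 to 6 and 10 to 15). The squarate branch (steps 7 to 9) joins at step 10.

**Three steps most likely to fail**

**Step 11.** The organolithium may attack the aryloxy-bearing olefinic carbon and expel the aryloxide. It may instead remove the vinylic proton of the dione, or the enol ether may hydrolyse during work-up. The fallback sets out from 13 and 6 and comes back at 27. Ring B is taken as a pre-formed arene. Phenol 13 is joined to fluoroaldehyde 6 under the SNAr conditions of step 3 (Cs2CO3, DMSO, 100 °C) to give the BCDE aldehyde F1. Baeyer–Villiger oxidation with mCPBA gives the BCDE aryl formate F2, and methanolysis (K2CO3, MeOH) releases 27, in which the B C-4 oxygen is already methylated.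

**Step 12.** The very electron-rich hydroquinone may be oxidised by air to the quinone during heating or isolation. Product hydroxyls may be acylated by the ketene, and adventitious acid may hydrolyse the enol ether before ring opening. The fallback sets out from 23 and comes back at 27.
- The carbinol is silylated (TBSOTf, 2,6-lutidine, CH2Cl2, 0 °C) to the cyclobutenone silyl ether F3.
- Thermolysis in toluene then gives the mono-silylated hydroquinone F4. Only its B C-4 hydroxyl is free, and it cannot pass to a quinone.
- MeI and K2CO3 in acetone give the silylated dimethyl ether F5, and TBAF in THF frees the B C-1 hydroxyl.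
- The two oxygens are thus told apart by construction, which also removes the selectivity demand of step 13.

**Step 14.** Coupling may be slow at a phenoxide flanked on both sides, so that hydrodebromination of 28 and oxidative degradation of 27 compete. The fallback sets out from 27 and comes back at 29. It is an oxidative Chan–Lam coupling with commercial 3,5-dimethoxyphenylboronic acid (Cu(OAc)2, pyridine, 4 Å molecular sieves, CH2Cl2, air, rt). The aryl group reaches copper by transmetalation rather than by activation of an aryl halide, and the C–O bond forms at room temperature. This fallback makes no compound outside the list (F0).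

**Further compounds**
F1 | step 11 | BCDE aldehyde, 2,4-dimethoxy-6-(CDE-aryloxy)benzaldehyde | COc1cc(OC)c(C=O)c(Oc2c(OC)cc(Oc3c(OC)cc(OC)cc3Oc3c(OC)cc(OC)cc3OC)cc2OC)c1
F2 | step 11 | BCDE aryl formate | COc1cc(OC)c(OC=O)c(Oc2c(OC)cc(Oc3c(OC)cc(OC)cc3Oc3c(OC)cc(OC)cc3OC)cc2OC)c1
F3 | step 12 | 4-(tert-butyldimethylsilyloxy)-4-(1-methoxyvinyl)-3-(CDE-aryloxy)cyclobut-2-en-1-one (racemic) | C=C(OC)C1(O[Si](C)(C)C(C)(C)C)C(Oc2c(OC)cc(Oc3c(OC)cc(OC)cc3Oc3c(OC)cc(OC)cc3OC)cc2OC)=CC1=O
F4 | step 12 | 4-(tert-butyldimethylsilyloxy)-3-methoxy-5-(CDE-aryloxy)phenol | Oc1cc(OC)c(O[Si](C)(C)C(C)(C)C)c(Oc2c(OC)cc(Oc3c(OC)cc(OC)cc3Oc3c(OC)cc(OC)cc3OC)cc2OC)c1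
F5 | step 12 | tert-butyl[2,4-dimethoxy-6-(CDE-aryloxy)phenoxy]dimethylsilane | COc1cc(OC)c(O[Si](C)(C)C(C)(C)C)c(Oc2c(OC)cc(Oc3c(OC)cc(OC)cc3Oc3c(OC)cc(OC)cc3OC)cc2OC)c1
F0 | step 14 | none | none
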